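Readings and results stem from a simulated flask with made-up constants, noise included.

The amber run, with the lower charge of starting material, loses it at a steady first-order pace: the constant read after 4.00 h is 0.0392 h⁻¹ and after 20.0 h it is 0.0384 h⁻¹. The ochre run, on the same enzyme charge, stalls by the first reading, with target averaging 1.70% and starting material at 98.9% after 20.0 h.

| setting | amber | ochre | Monday's | Thursday's | Wednesday's | Tuesday's | Saturday's |
|---|---|---|---|---|---|---|---|
| starting material | 0.032 M | 0.59 M | 0.025 M | 0.050 M | 0.10 M | 0.20 M | 0.40 M |
| enzyme | 5.4 µM | 5.4 µM | 5.4 µM | 5.4 µM | 5.4 µM | 5.4 µM | 5.4 µM |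
| remark | run made earlier | run made earlier |  |  |  |  |  |
| time |  |  | 40 h | 40 h | 40 h | 40 h | 40 h |

- amber (time / h: target / %, starting material / %): 4.00: 14.0, 85.5; 8.00: 25.5, 72.8; 12.0: 34.2, 61.4; 15.0: 39.6, 55.6; 20.0: 46.9, 46.4
- ochre (time / h: target / %, starting material / %): 4.00: 2.2, 98.8; 8.00: 2.0, 97.7; 12.0: 1.3, 98.3; 15.0: 1.9, 97.9; 20.0: 1.1, 98.9

(standard deviation of a reading: 0.5 percentage points)

- "hardly changes" means that all values lie within two and a half points (for a concentration: within two and a half percent of the largest)

* [target] at the end for Monday's, Thursday's, Wednesday's, Tuesday's, Saturday's, in this order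
* how the row runs (rises all the way / hardly changes / rises, then falls / falls, then rises / falls all the way)

This reckoning takes the stall as enzyme death and lets the risk per turnover grow in proportion to [starting material]. Target made per enzyme lost then goes as one over [starting material]. While [starting material] stays nearly constant, integrating over the whole enzyme charge gives a ceiling, [target] = B/[starting material]. This is a total turnover number multiplied by the enzyme charge. The ochre run gives B, the ceiling product, target ceiling times charge, as a reading of 0.00592 M^2. At the amber charge the ceiling is 0.185 M, more than the charge itself, so this reckoning puts no stop on the amber run.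

The row can now be drawn against charge. It starts as a straight line of slope 68.7%, which is the amber target share of material consumed multiplied by first-order conversion at 40 h. That line gives 0.0172 M for Monday's flask and 0.0343 M for Thursday's. It crosses the ceiling at 0.0928 M, just below Wednesday's charge, so the knee falls there, with Wednesday's flask under 0.0592 M. Beyond the knee this reckoning follows the ceiling down, to 0.0296 M for Tuesday's flask and 0.0148 M for Saturday's.

The forecast, close to this but not the same, gives 0.018 M, 0.034 M, 0.05 M, 0.03 M and 0.015 M, rises, then falls, and says “the row peaks near 0.1 M”. The flasks give 0.0154 M, 0.0290 M, 0.0430 M, 0.0276 M and 0.0129 M, rises, then falls, turning at 0.10 M.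

    target ⇌ isomer of the product (K = 0.320, k = 2.70 × 10⁻⁴ min⁻¹)
    complex ⇌ enzyme + target (K = 1.20 M, k = 29.0 min⁻¹)
    starting material + complex → spent catalyst (k = 0.0240 L mol⁻¹ min⁻¹)
    starting material + enzyme ⇌ complex (K = 5.10 L mol⁻¹, k = 37000 L mol⁻¹ min⁻¹)

On the falling side the ceiling stands higher than the flasks: Saturday's 0.0148 M against 0.0129 M, and Tuesday's 0.0296 M against 0.0276 M. Wednesday's 0.0430 M lies lower than its ceiling. The largest single effect on Saturday's target is the reaction of starting material with complex to spent catalyst: the same run without that step ends at 0.173 M instead of 0.0129 M. The stall shows early in Tuesday's flask, where target stands at 13.7% after 20.0 h and at 13.8% after 40.0 h, with spent catalyst at 99.0% of the catalyst charged.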